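**Strategy.** The six-membered carbocycle carries its ketone at C1 and the propanoyloxy oxygen at C4, para to each other; this 1,4-dioxygenation is traced back to cyclohexa-1,3-diene. In one flask, singlet oxygen bridges the diene termini and a cinchona-derived base opens the meso peroxide enantioselectively, so both C–O bonds and the C4 stereocentre arise from an unfunctionalised, achiral hydrocarbon. The resulting (R)-4-hydroxyenone then directs every later centre: isopropyl enters anti at C5, oxygen anti at C6, C2=C3 and the C2 hydroxymethyl follow, and a late Mitsunobu inversion turns C4 cis to isopropyl.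

Key step: step 1

Remark on numbering: in the prose, ring atoms carry the target numbering (C1 ketone, C2 hydroxymethyl-bearing alkene carbon, C3 alkene CH, C4 propanoyloxy carbon, C5 isopropyl carbon, C6 acyloxy carbon; C7 is the hydroxymethyl carbon). Systematic names use their own locants.

Assumption: 9-O-acetylcupreine is taken to be the pseudoenantiomer that leads to the R enone; if a trial run shows the opposite sense, 9-O-acetylcupreidine replaces it and nothing else changes.

**Step 1**
Reactants: 1 cyclohexa-1,3-diene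
Product: 3 (4R)-4-hydroxycyclohex-2-en-1-one, via meso endoperoxide 2 (not isolated)
Conditions: O2, 5,10,15,20-tetraphenylporphyrin (cat.), visible light, CH2Cl2, 0 °C; then Ar purge, 9-O-acetylcupreine (5–10 mol %), CH2Cl2, 0 °C to rt
Reagents that add atoms: dioxygen, O=O
Why: Photosensitised singlet oxygen adds suprafacially across the termini of the s-cis diene in a [4+2] cycloaddition, the mode by which the temporary 2,3-dioxabicyclo[2.2.2]octene ring is closed; no ring from this step survives in the product. The quinuclidine nitrogen of the catalyst then removes one of the two enantiotopic bridgehead hydrogens while the O–O bond breaks in an E2-like fashion (Kornblum–DeLaMare rearrangement), the closest known form being the cinchona-amine-catalysed desymmetrisation of meso bicyclic endoperoxides. The single new stereocentre (C4, R) is controlled by the catalyst alone, its phenolic hydroxyl being expected to hydrogen-bond the departing peroxide oxygen and fix which bridgehead C–H faces the base. Only enantiotopic-group selectivity is needed, because the mirror plane of the peroxide makes both deprotonations constitutionally identical. Adding the base only after irradiation has ended and oxygen has been purged should protect the amine from singlet oxygen and avoids isolating the peroxide, while low loading and temperature should limit base-induced isomerisation of the γ-hydroxy enone.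

**Step 2**
Reactants: 3 (4R)-4-hydroxycyclohex-2-en-1-one
Product: 4 (4R)-4-[(tert-butyldimethylsilyl)oxy]cyclohex-2-en-1-one
Conditions: TBSCl, imidazole, CH2Cl2, 0 °C to rt
Reagents that add atoms: tert-butyldimethylsilyl chloride, CC(C)(C)[Si](C)(C)Cl
Why: Imidazole-promoted O-silylation of the only hydroxyl is routine, leaves C4 untouched and installs the bulky ether that steers the next addition, the mild base keeping the γ-hydroxy enone from isomerising.

**Step 3**
Reactants: 4 (4R)-4-[(tert-butyldimethylsilyl)oxy]cyclohex-2-en-1-one; 5 isopropylmagnesium chloride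
Product: 6 (3R,4R)-4-[(tert-butyldimethylsilyl)oxy]-3-isopropyl-1-[(trimethylsilyl)oxy]cyclohex-1-ene (3,4-trans)
Conditions: TMSCl, CuI (10 mol %), LiCl (20 mol %), THF, −78 °C, slow addition of iPrMgCl; Et3N, cold aq. NaHCO3/pentane work-up
Reagents that add atoms: chlorotrimethylsilane, C[Si](C)(C)Cl
Why: Copper-catalysed 1,4-addition of the Grignard reagent with chlorosilane acceleration and in situ enolate trapping should deliver isopropyl to C5 on the face opposite the C4 silyloxy group, as is general for 4-silyloxycyclohexenones, so C5 is set trans to C4 and the C1=C6 enol silane is fixed regiochemically for the next step.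

**Step 4**
Reactants: 6 (3R,4R)-4-[(tert-butyldimethylsilyl)oxy]-3-isopropyl-1-[(trimethylsilyl)oxy]cyclohex-1-ene
Product: 8 (2R,3R,4R)-4-[(tert-butyldimethylsilyl)oxy]-2-hydroxy-3-isopropylcyclohexan-1-one, via trimethylsilyloxy ketone 7 (not isolated)
Conditions: mCPBA, NaHCO3, CH2Cl2, −20 to 0 °C; then citric acid, MeOH, 0 °C
Reagents that add atoms: 3-chloroperbenzoic acid, OOC(=O)c1cccc(Cl)c1
Why: Rubottom oxidation: the peracid should epoxidise the enol silane at C6 on the face anti to the adjacent C5 isopropyl group, the silyloxy epoxide opens with 1,4-silyl shift to the α-silyloxy ketone and brief acidic methanolysis frees the C6 hydroxyl, giving the all-trans (all-equatorial, also thermodynamically preferred) arrangement while the hindered TBS ether survives.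

**Step 5**
Reactants: 8 (2R,3R,4R)-4-[(tert-butyldimethylsilyl)oxy]-2-hydroxy-3-isopropylcyclohexan-1-one
Product: 11 (4R,5R,6R)-4-[(tert-butyldimethylsilyl)oxy]-6-hydroxy-5-isopropylcyclohex-2-en-1-one, via bis(trimethylsilyl) enol ether 9 (not isolated), via trimethylsilyloxy enone 10 (not isolated)
Conditions: TMSCl (4 equiv), LDA (commercial solution, 2.3 equiv), THF, −78 °C; solvent exchange; Pd(OAc)2 (1.1 equiv), MeCN, rt; then citric acid, MeOH, 0 °C
Reagents that add atoms: none
Why: Saegusa–Ito dehydrogenation: with chlorosilane present the amide base first silylates the C6 hydroxyl and then removes a proton kinetically from the unhindered C2 methylene (C6–H is shielded by its silyloxy group and the C5 branch), the C1=C2 enol silane transmetallates to Pd(OAc)2 and β-hydride elimination from C3 gives the C2=C3 enone, after which the labile C6 trimethylsilyl ether is methanolysed; no stereocentre is involved.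

**Step 6**
Reactants: 11 (4R,5R,6R)-4-[(tert-butyldimethylsilyl)oxy]-6-hydroxy-5-isopropylcyclohex-2-en-1-one
Product: 12 (4R,5R,6R)-4-[(tert-butyldimethylsilyl)oxy]-6-hydroxy-2-(hydroxymethyl)-5-isopropylcyclohex-2-en-1-one
Conditions: 37 % aq. CH2O, DMAP (0.3 equiv), THF/H2O, rt
Reagents that add atoms: formaldehyde, C=O
Why: Morita–Baylis–Hillman reaction: DMAP adds reversibly to C3, the resulting C2 enolate captures formaldehyde and loss of the amine restores the enone with the hydroxymethyl group at C2, a transformation established for 4-oxygenated cyclohex-2-enones that creates no stereocentre and should tolerate the silyl ether and the free α-ketol.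

**Step 7**
Reactants: 12 (4R,5R,6R)-4-[(tert-butyldimethylsilyl)oxy]-6-hydroxy-2-(hydroxymethyl)-5-isopropylcyclohex-2-en-1-one
Product: 13 (4R,5R,6R)-4-[(tert-butyldimethylsilyl)oxy]-2-{[(tert-butyldiphenylsilyl)oxy]methyl}-6-hydroxy-5-isopropylcyclohex-2-en-1-one
Conditions: TBDPSCl (1.05 equiv), imidazole, CH2Cl2, 0 °C
Reagents that add atoms: tert-butyl(chloro)diphenylsilane, CC(C)(C)[Si](Cl)(c1ccccc1)c1ccccc1
Why: Silylation with the bulky chlorosilane at low temperature should discriminate the unhindered primary allylic C7 hydroxyl from the secondary C6 hydroxyl flanked by the ketone and the isopropyl-bearing carbon, leaving the latter free for acylation.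

**Step 8**
Reactants: 14 glycolaldehyde dimer (1,4-dioxane-2,5-diol, 0.55 equiv); 15 ethyl 2-(triphenylphosphoranylidene)propanoate
Product: 16 ethyl (2E)-4-hydroxy-2-methylbut-2-enoate
Conditions: CH2Cl2, reflux
Reagents that add atoms: none
Why: Wittig olefination of glycolaldehyde, released from its dimer on warming, with a stabilised α-methyl ylide should give the trisubstituted enoate with E geometry (ester trans to CH2OH) under the usual thermodynamic control of stabilised ylides.

**Step 9**
Reactants: 16 ethyl (2E)-4-hydroxy-2-methylbut-2-enoate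
Product: 17 ethyl (2E)-4-[(tert-butyldiphenylsilyl)oxy]-2-methylbut-2-enoate
Conditions: TBDPSCl, imidazole, DMF, rt
Reagents that add atoms: tert-butyl(chloro)diphenylsilane, CC(C)(C)[Si](Cl)(c1ccccc1)c1ccccc1
Why: Standard silylation of the primary allylic alcohol with the same acid-resistant group used at C7, so that both can be removed together at the end.

**Step 10**
Reactants: 17 ethyl (2E)-4-[(tert-butyldiphenylsilyl)oxy]-2-methylbut-2-enoate
Product: 18 (2E)-4-[(tert-butyldiphenylsilyl)oxy]-2-methylbut-2-enoic acid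
Conditions: LiOH, THF/MeOH/H2O, rt to 40 °C; then 1 M HCl to pH 3
Reagents that add atoms: lithium hydroxide, [Li+].[OH-]
Why: Saponification of the ethyl ester with aqueous LiOH leaves the base-stable silyl ether and the E alkene untouched, and careful acidification liberates the free acid.

**Step 11**
Reactants: 13 (4R,5R,6R)-4-[(tert-butyldimethylsilyl)oxy]-2-{[(tert-butyldiphenylsilyl)oxy]methyl}-6-hydroxy-5-isopropylcyclohex-2-en-1-one; 18 (2E)-4-[(tert-butyldiphenylsilyl)oxy]-2-methylbut-2-enoic acid
Product: 20 (1R,5R,6R)-5-[(tert-butyldimethylsilyl)oxy]-3-{[(tert-butyldiphenylsilyl)oxy]methyl}-2-oxo-6-(propan-2-yl)cyclohex-3-en-1-yl (2E)-4-[(tert-butyldiphenylsilyl)oxy]-2-methylbut-2-enoate, via mixed anhydride 19 (not isolated)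
Conditions: 18, 2,4,6-trichlorobenzoyl chloride, Et3N, toluene, rt; then 13, DMAP, toluene, rt
Reagents that add atoms: none
Why: Yamaguchi esterification: the acid is activated as its mixed anhydride, which DMAP transfers to the hindered secondary C6 hydroxyl (the only free one) with retention at C6, a protocol suited to sluggish α-branched unsaturated acids.

**Step 12**
Reactants: 20 (1R,5R,6R)-5-[(tert-butyldimethylsilyl)oxy]-3-{[(tert-butyldiphenylsilyl)oxy]methyl}-2-oxo-6-(propan-2-yl)cyclohex-3-en-1-yl (2E)-4-[(tert-butyldiphenylsilyl)oxy]-2-methylbut-2-enoate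
Product: 21 (1R,5R,6S)-3-{[(tert-butyldiphenylsilyl)oxy]methyl}-5-hydroxy-2-oxo-6-(propan-2-yl)cyclohex-3-en-1-yl (2E)-4-[(tert-butyldiphenylsilyl)oxy]-2-methylbut-2-enoate
Conditions: camphorsulfonic acid (0.3 equiv), MeOH/CH2Cl2 (1:1), 0 °C to rt
Reagents that add atoms: none
Why: Acid-catalysed methanolysis should cleave the secondary tert-butyldimethylsilyl ether while the primary tert-butyldiphenylsilyl ethers, which are far more stable to acid, persist, and the acidic medium avoids 1,3-acyl migration from the C6 oxygen to the freed cis C4 hydroxyl.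

**Step 13**
Reactants: 21 (1R,5R,6S)-3-{[(tert-butyldiphenylsilyl)oxy]methyl}-5-hydroxy-2-oxo-6-(propan-2-yl)cyclohex-3-en-1-yl (2E)-4-[(tert-butyldiphenylsilyl)oxy]-2-methylbut-2-enoate
Product: 22 (1R,5S,6S)-3-{[(tert-butyldiphenylsilyl)oxy]methyl}-2-oxo-5-(propanoyloxy)-6-(propan-2-yl)cyclohex-3-en-1-yl (2E)-4-[(tert-butyldiphenylsilyl)oxy]-2-methylbut-2-enoate
Conditions: EtCO2H (3 equiv), PPh3, DIAD, THF, 0 °C to rt
Reagents that add atoms: propanoic acid, CCC(=O)O
Why: Mitsunobu esterification: the C4 hydroxyl is activated as its oxyphosphonium ion and displaced by propanoate in an SN2 process with inversion (R to S), placing the ester cis to isopropyl; elimination is disfavoured because the C5 hydrogen is syn to the leaving group, SN2' attack would have to occur at the fully substituted enone α-carbon C2, and the C6 ester on the same face as the leaving group cannot participate.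

**Step 14**
Reactants: 22 (1R,5S,6S)-3-{[(tert-butyldiphenylsilyl)oxy]methyl}-2-oxo-5-(propanoyloxy)-6-(propan-2-yl)cyclohex-3-en-1-yl (2E)-4-[(tert-butyldiphenylsilyl)oxy]-2-methylbut-2-enoate
Product: 23 (1R,5S,6S)-3-(hydroxymethyl)-2-oxo-5-(propanoyloxy)-6-(propan-2-yl)cyclohex-3-en-1-yl (2E)-4-hydroxy-2-methylbut-2-enoate (CNP0285949.1)
Conditions: HF·pyridine, pyridine, THF, 0 °C to rt
Reagents that add atoms: none
Why: Buffered HF·pyridine should remove both primary silyl ethers by fluoride attack at silicon under mildly acidic conditions that leave the two esters, the enone and all three stereocentres untouched, a basic fluoride source being avoided because of the acyloxy ketone.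

**Compound list**

1 | cyclohexa-1,3-diene | C1=CC=CCC1 | starting material
2 | (1R,4S)-2,3-dioxabicyclo[2.2.2]oct-5-ene (meso endoperoxide, formed and consumed in the flask) | C1C[C@@H]2C=C[C@H]1OO2 | intermediate
3 | (4R)-4-hydroxycyclohex-2-en-1-one | O[C@@H]1CCC(=O)C=C1 | intermediate
4 | (4R)-4-[(tert-butyldimethylsilyl)oxy]cyclohex-2-en-1-one | CC(C)(C)[Si](C)(C)O[C@@H]1CCC(=O)C=C1 | intermediate
5 | isopropylmagnesium chloride | CC(C)[Mg]Cl | starting material
6 | (3R,4R)-4-[(tert-butyldimethylsilyl)oxy]-3-isopropyl-1-[(trimethylsilyl)oxy]cyclohex-1-ene | CC(C)(C)[Si](C)(C)O[C@@H]1CCC(O[Si](C)(C)C)=C[C@H]1C(C)C | intermediate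
7 | (2R,3S,4R)-4-[(tert-butyldimethylsilyl)oxy]-3-isopropyl-2-[(trimethylsilyl)oxy]cyclohexan-1-one (formed and consumed in the flask) | CC(C)(C)[Si](C)(C)O[C@@H]1CCC(=O)[C@H](O[Si](C)(C)C)[C@H]1C(C)C | intermediate
8 | (2R,3R,4R)-4-[(tert-butyldimethylsilyl)oxy]-2-hydroxy-3-isopropylcyclohexan-1-one | CC(C)(C)[Si](C)(C)O[C@@H]1CCC(=O)[C@H](O)[C@H]1C(C)C | intermediate
9 | (4R,5S,6R)-4-[(tert-butyldimethylsilyl)oxy]-5-isopropyl-1,6-bis[(trimethylsilyl)oxy]cyclohex-1-ene (formed and consumed in the flask) | CC(C)(C)[Si](C)(C)O[C@@H]1CC=C(O[Si](C)(C)C)[C@H](O[Si](C)(C)C)[C@H]1C(C)C | intermediate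
10 | (4R,5S,6R)-4-[(tert-butyldimethylsilyl)oxy]-5-isopropyl-6-[(trimethylsilyl)oxy]cyclohex-2-en-1-one (formed and consumed in the flask) | CC(C)(C)[Si](C)(C)O[C@@H]1C=CC(=O)[C@H](O[Si](C)(C)C)[C@H]1C(C)C | intermediate
11 | (4R,5R,6R)-4-[(tert-butyldimethylsilyl)oxy]-6-hydroxy-5-isopropylcyclohex-2-en-1-one | CC(C)(C)[Si](C)(C)O[C@@H]1C=CC(=O)[C@H](O)[C@H]1C(C)C | intermediate
12 | (4R,5R,6R)-4-[(tert-butyldimethylsilyl)oxy]-6-hydroxy-2-(hydroxymethyl)-5-isopropylcyclohex-2-en-1-one | CC(C)(C)[Si](C)(C)O[C@@H]1C=C(CO)C(=O)[C@H](O)[C@H]1C(C)C | intermediate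
13 | (4R,5R,6R)-4-[(tert-butyldimethylsilyl)oxy]-2-{[(tert-butyldiphenylsilyl)oxy]methyl}-6-hydroxy-5-isopropylcyclohex-2-en-1-one | CC(C)(C)[Si](C)(C)O[C@@H]1C=C(CO[Si](c2ccccc2)(c2ccccc2)C(C)(C)C)C(=O)[C@H](O)[C@H]1C(C)C | intermediate
14 | glycolaldehyde dimer (1,4-dioxane-2,5-diol, stereoisomer mixture) | OC1COC(O)CO1 | starting material
15 | ethyl 2-(triphenylphosphoranylidene)propanoate | CCOC(=O)C(C)=P(c1ccccc1)(c1ccccc1)c1ccccc1 | starting material
16 | ethyl (2E)-4-hydroxy-2-methylbut-2-enoate | CCOC(=O)/C(C)=C/CO | intermediate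
17 | ethyl (2E)-4-[(tert-butyldiphenylsilyl)oxy]-2-methylbut-2-enoate | CCOC(=O)/C(C)=C/CO[Si](c1ccccc1)(c1ccccc1)C(C)(C)C | intermediate
18 | (2E)-4-[(tert-butyldiphenylsilyl)oxy]-2-methylbut-2-enoic acid | OC(=O)/C(C)=C/CO[Si](c1ccccc1)(c1ccccc1)C(C)(C)C | intermediate
19 | (2E)-4-[(tert-butyldiphenylsilyl)oxy]-2-methylbut-2-enoic 2,4,6-trichlorobenzoic anhydride (formed and consumed in the flask) | O=C(OC(=O)c1c(Cl)cc(Cl)cc1Cl)/C(C)=C/CO[Si](c1ccccc1)(c1ccccc1)C(C)(C)C | intermediate
20 | (1R,5R,6R)-5-[(tert-butyldimethylsilyl)oxy]-3-{[(tert-butyldiphenylsilyl)oxy]methyl}-2-oxo-6-(propan-2-yl)cyclohex-3-en-1-yl (2E)-4-[(tert-butyldiphenylsilyl)oxy]-2-methylbut-2-enoate | CC(C)(C)[Si](C)(C)O[C@@H]1C=C(CO[Si](c2ccccc2)(c2ccccc2)C(C)(C)C)C(=O)[C@H](OC(=O)/C(C)=C/CO[Si](c2ccccc2)(c2ccccc2)C(C)(C)C)[C@H]1C(C)C | intermediate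
21 | (1R,5R,6S)-3-{[(tert-butyldiphenylsilyl)oxy]methyl}-5-hydroxy-2-oxo-6-(propan-2-yl)cyclohex-3-en-1-yl (2E)-4-[(tert-butyldiphenylsilyl)oxy]-2-methylbut-2-enoate | O[C@@H]1C=C(CO[Si](c2ccccc2)(c2ccccc2)C(C)(C)C)C(=O)[C@H](OC(=O)/C(C)=C/CO[Si](c2ccccc2)(c2ccccc2)C(C)(C)C)[C@H]1C(C)C | intermediate
22 | (1R,5S,6S)-3-{[(tert-butyldiphenylsilyl)oxy]methyl}-2-oxo-5-(propanoyloxy)-6-(propan-2-yl)cyclohex-3-en-1-yl (2E)-4-[(tert-butyldiphenylsilyl)oxy]-2-methylbut-2-enoate | CCC(=O)O[C@H]1C=C(CO[Si](c2ccccc2)(c2ccccc2)C(C)(C)C)C(=O)[C@H](OC(=O)/C(C)=C/CO[Si](c2ccccc2)(c2ccccc2)C(C)(C)C)[C@H]1C(C)C | intermediate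
23 | (1R,5S,6S)-3-(hydroxymethyl)-2-oxo-5-(propanoyloxy)-6-(propan-2-yl)cyclohex-3-en-1-yl (2E)-4-hydroxy-2-methylbut-2-enoate | CCC(=O)O[C@H]1C=C(CO)C(=O)[C@H](OC(=O)/C(C)=C/CO)[C@H]1C(C)C | target

**Step count and risk**

Total step count: 14. Longest linear sequence: 11 steps (steps 1–7 and 11–14); steps 8–10 form the side-chain branch.

Steps most likely to fail:

1. Step 1: discrimination between the two enantiotopic bridgehead hydrogens of the small, rigid bicyclic peroxide may be incomplete, or an uncatalysed background rearrangement may erode it. Fallback, setting out from 2 and returning at 4: the peroxide bond of 2 is reduced in the same flask with thiourea in MeOH to meso (1R,4S)-cyclohex-2-ene-1,4-diol F1. A lipase with vinyl acetate, screened for acylation of the S-configured carbinol carbon, should then desymmetrise the diol to (1S,4R)-4-hydroxycyclohex-2-en-1-yl acetate F2. Silylation (TBSCl, imidazole) gives (1S,4R)-4-[(tert-butyldimethylsilyl)oxy]cyclohex-2-en-1-yl acetate F3, methanolysis (K2CO3, MeOH) gives (1S,4R)-4-[(tert-butyldimethylsilyl)oxy]cyclohex-2-en-1-ol F4, and allylic oxidation with MnO2 in CH2Cl2 gives 4. The source of asymmetry is thus moved from the base-mediated rearrangement to an enzymatic desymmetrisation of the diol.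

2. Step 13: displacement at the hindered C4 oxyphosphonium by the weakly acidic propanoic acid may be slow, so that the activated alcohol is consumed by acylation with retention or by decomposition. Fallback, setting out from 21 and returning at 22: the Mitsunobu reaction is run with the stronger chloroacetic acid (PPh3, DIAD, toluene) to give the inverted (1R,5S,6S)-3-{[(tert-butyldiphenylsilyl)oxy]methyl}-5-[(chloroacetyl)oxy]-2-oxo-6-(propan-2-yl)cyclohex-3-en-1-yl (2E)-4-[(tert-butyldiphenylsilyl)oxy]-2-methylbut-2-enoate F6. The chloroacetate alone is then cleaved with thiourea and NaHCO3 in EtOH to (1R,5S,6S)-3-{[(tert-butyldiphenylsilyl)oxy]methyl}-5-hydroxy-2-oxo-6-(propan-2-yl)cyclohex-3-en-1-yl (2E)-4-[(tert-butyldiphenylsilyl)oxy]-2-methylbut-2-enoate F7, which is acylated with propanoic anhydride, pyridine and catalytic DMAP to 22.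

3. Step 6: amine addition at C3, next to the silyloxy-bearing C4, may be slow or unproductive, so that hydroxymethylation stalls while the free α-ketol degrades in the basic aqueous medium. Fallback, setting out from 11 and returning at 12: α-iodination of the enone with I2 and pyridine in CH2Cl2 gives (4S,5R,6R)-4-[(tert-butyldimethylsilyl)oxy]-6-hydroxy-2-iodo-5-isopropylcyclohex-2-en-1-one F5. Stille coupling with (tributylstannyl)methanol and Pd(PPh3)4 in dioxane at 80 °C then installs the hydroxymethyl group under neutral conditions and gives 12.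

**Further compounds**

F1 | step 1 | (1R,4S)-cyclohex-2-ene-1,4-diol (meso, cis) | O[C@@H]1CC[C@H](O)C=C1
F2 | step 1 | (1S,4R)-4-hydroxycyclohex-2-en-1-yl acetate | O[C@@H]1CC[C@H](OC(C)=O)C=C1
F3 | step 1 | (1S,4R)-4-[(tert-butyldimethylsilyl)oxy]cyclohex-2-en-1-yl acetate | CC(C)(C)[Si](C)(C)O[C@@H]1CC[C@H](OC(C)=O)C=C1
F4 | step 1 | (1S,4R)-4-[(tert-butyldimethylsilyl)oxy]cyclohex-2-en-1-ol | CC(C)(C)[Si](C)(C)O[C@@H]1CC[C@H](O)C=C1
F5 | step 6 | (4S,5R,6R)-4-[(tert-butyldimethylsilyl)oxy]-6-hydroxy-2-iodo-5-isopropylcyclohex-2-en-1-one | CC(C)(C)[Si](C)(C)O[C@@H]1C=C(I)C(=O)[C@H](O)[C@H]1C(C)C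
F6 | step 13 | (1R,5S,6S)-3-{[(tert-butyldiphenylsilyl)oxy]methyl}-5-[(chloroacetyl)oxy]-2-oxo-6-(propan-2-yl)cyclohex-3-en-1-yl (2E)-4-[(tert-butyldiphenylsilyl)oxy]-2-methylbut-2-enoate | ClCC(=O)O[C@H]1C=C(CO[Si](c2ccccc2)(c2ccccc2)C(C)(C)C)C(=O)[C@H](OC(=O)/C(C)=C/CO[Si](c2ccccc2)(c2ccccc2)C(C)(C)C)[C@H]1C(C)C
F7 | step 13 | (1R,5S,6S)-3-{[(tert-butyldiphenylsilyl)oxy]methyl}-5-hydroxy-2-oxo-6-(propan-2-yl)cyclohex-3-en-1-yl (2E)-4-[(tert-butyldiphenylsilyl)oxy]-2-methylbut-2-enoate | O[C@H]1C=C(CO[Si](c2ccccc2)(c2ccccc2)C(C)(C)C)C(=O)[C@H](OC(=O)/C(C)=C/CO[Si](c2ccccc2)(c2ccccc2)C(C)(C)C)[C@H]1C(C)C
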